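Take over blue and green as a single charge: the two flasks differ in when they stop, green at 2.5 h and blue at 5.0 h.

| flask | substrate | partner | protic impurity | remark | time |
|---|---|---|---|---|---|
| alder | 0.40 M | 2.4 M | 0.016 M | run made earlier |  |
| maple | 1.6 M | 2.4 M | 0.016 M | run made earlier |  |
| blue | 0.80 M | 2.40 M | 0.0160 M |  | 5.0 h |
| green | 0.80 M | 2.40 M | 0.0160 M |  | 2.5 h |

| run | time / h | target / % | side product / % | substrate / % |
|---|---|---|---|---|
| alder | 0.250 | 6.0 | 7.1 | 87.3 |
| alder | 0.417 | 9.3 | 10.9 | 80.1 |
| alder | 0.833 | 15.9 | 19.7 | 64.4 |
| alder | 1.50 | 22.2 | 30.3 | 48.0 |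
| alder | 3.00 | 25.3 | 46.7 | 28.4 |
| maple | 0.250 | 6.3 | 6.5 | 87.3 |
| maple | 0.833 | 14.9 | 19.6 | 65.5 |
| maple | 1.33 | 19.3 | 28.2 | 52.0 |
| maple | 2.00 | 22.0 | 36.9 | 39.9 |
| maple | 3.00 | 22.8 | 47.7 | 29.2 |

(each reading ± 0.3 percentage points)

* which of these there is most of at the end, counted by the substrate in it, blue (substrate / target / side product)
* which of these there is most of at the end, counted by the substrate in it, green (substrate / target / side product)
* how much there is at the end of the one of these that leads, in percent of the substrate charged: blue
* how much there is at the end of the one of these that leads, in percent of the substrate charged: green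



Leave the substrate charge alone: a 4.00-fold change from alder to maple moved substrate at 3.00 h from 28.4% to 29.2%, so I pooled the two runs there. I write A for substrate, P for target and Q for side product, each in percent of the substrate charged, and Ā for the logarithmic mean of A over an interval. Over maple's last hour Q rose 11 percentage points and P rose 0.8 points, so I counted the late flask by Q, with k = ΔQ/(Δt·Ā):

alder, 1.50 h to 3.00 h: k = 0.293 h⁻¹

maple, 1.33 h to 3.00 h: k = 0.296 h⁻¹

I carried their mean, 0.294 h⁻¹, the side-product constant, a first-order rate constant: side product gained per hour per unit of substrate present. With P held at the pooled 24.0% and A starting from the pooled 28.8%, A falls exponentially with k and Q takes the remainder of the charge: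

green: A = 33.4%, Q = 42.6%

blue: A = 16.0%, Q = 60.0%

Side product leads in both flasks, by my reckoning.

The forecast also named side product for blue and side product for green, at 61% (56% to 66%) and 42% (40.5% to 43.5%), higher than mine in blue and lower in green, holding that “substrate loss is effectively first order”.

Blue gave side product at 60.2%, and green gave side product at 42.4%.

    substrate → side product (k = 0.00490 min⁻¹)
    substrate + partner ⇌ target (K = 0.380 M⁻¹, k = 0.00190 M⁻¹ min⁻¹)
    partner + protic impurity → quenched reagent (k = 0.0820 M⁻¹ min⁻¹)

In green at 2.50 h, the loss of substrate to side product ran 1.2 times the forward making of target. Applied to green's substrate from 53.4% at 1.25 h to 33.3% at 2.50 h, k counts 16 points of side product gained. In a neighbour of green charged with 0.96 M of partner, substrate fell to 41.2% by 2.50 h; k counts 48.7% of side product, and that neighbour held 47.8%.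

The readings were computed with made-up constants; noise was put on by code.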